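## Retrosynthetic overview

- The target is cut across an isoprene unit into three pieces: the [(1S)-2,6,6-trimethylcyclohex-2-en-1-yl]methyl radical, isoprene, and 2-hydroxy-5-methoxy-1,4-benzoquinone. The radical adds to isoprene (new CH2–CH2 bond), and the resulting allyl–palladium species is captured at quinone C3.
- The radical comes from the (S)-cyclohexenylacetic acid. The acid comes from a Johnson–Claisen chirality transfer on (R)-2,4,4-trimethylcyclohex-2-en-1-ol, which comes from CBS reduction of the enone.
- The enone comes from a Robinson annulation of isobutyraldehyde with ethyl vinyl ketone. The quinone partner comes from p-benzoquinone by double methoxylation and mono-hydrolysis.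
- Ring order: the cyclohexene ring is the only ring constructed (step 1). The quinone ring is carried in intact from p-benzoquinone.

Assumption: the SMILES is read as the (1S) ring stereocentre and the (2E) side-chain alkene; one-pot sequences without isolation are counted as one step.

## Route

Step 1
Reactants: 1 2-methylpropanal (isobutyraldehyde); 2 pent-1-en-3-one (ethyl vinyl ketone)
Product: 4 2,4,4-trimethylcyclohex-2-en-1-one, via Michael adduct 3 (not isolated)
Conditions: H2SO4 (cat.), neat, 45–50 °C; then toluene, reflux, Dean–Stark
Reagents that add atoms: none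
Why: Robinson annulation: acid-catalysed Michael addition of the aldehyde enol gives the 1,5-keto-aldehyde, whose only six-membered aldol condensation (ketone CH2 onto the non-enolisable aldehyde) closes the ring; no stereocentre is formed.

Step 2
Reactants: 4 2,4,4-trimethylcyclohex-2-en-1-one
Product: 5 (1R)-2,4,4-trimethylcyclohex-2-en-1-ol
Conditions: (S)-Me-CBS (10 mol%), BH3·SMe2 (0.7 equiv), THF, −20 °C; MeOH quench, aqueous work-up
Reagents that add atoms: none
Why: Corey–Bakshi–Shibata reduction: the ketone binds the oxazaborolidine with the 2-methylalkenyl flank as the large group, so hydride is delivered to one face and the (R)-carbinol is formed (the same sense as α-tetralone giving the (R)-alcohol with the (S)-catalyst).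

Step 3
Reactants: 5 (1R)-2,4,4-trimethylcyclohex-2-en-1-ol; 6 1,1,1-trimethoxyethane (trimethyl orthoacetate)
Product: 9 2-[(1S)-2,6,6-trimethylcyclohex-2-en-1-yl]acetic acid, via ketene acetal 7 (not isolated), via methyl ester 8 (not isolated)
Conditions: 6 (6 equiv), EtCO2H (10 mol%), xylenes, 140 °C, sealed tube; evaporate; then LiOH·H2O, THF/MeOH/H2O, 60 °C; HCl work-up
Reagents that add atoms: lithium hydroxide, [Li+].[OH-]
Why: Johnson–Claisen rearrangement: the suprafacial [3,3] shift forms the new C–C bond at C3 on the ring face that carried the C1–O bond, so the (R)-carbinol is relayed into the (S) ring stereocentre while the alkene moves to the 2,3-position; the crude ester is saponified in the same pot.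

Step 4
Reactants: 10 1,4-benzoquinone
Product: 12 2,5-dimethoxy-1,4-benzoquinone, via methoxybenzoquinone 11 (not isolated)
Conditions: MeOH, ZnCl2 (fused), 60 °C (three equivalents of 10 per product; two serve as oxidant)
Reagents that add atoms: methanol, CO
Why: Lewis-acid-promoted oxa-Michael addition of methanol followed by reoxidation of each adduct by excess 10, run twice; the second methoxy group enters the enone not deactivated by the first, giving the 2,5-pattern, and the product crystallises out.

Step 5
Reactants: 12 2,5-dimethoxy-1,4-benzoquinone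
Product: 13 2-hydroxy-5-methoxy-1,4-benzoquinone
Conditions: NaOH (1.05 equiv), H2O/THF, 0 °C to rt; then 1 M HCl
Reagents that add atoms: sodium hydroxide, [Na+].[OH-]
Why: Addition–elimination hydrolysis of a vinylogous ester: after the first methoxy group is displaced the product is a vinylogous carboxylate anion, which is deactivated toward a second hydroxide attack, so the reaction stops at the mono-hydroxy quinone.

Step 6
Reactants: 9 2-[(1S)-2,6,6-trimethylcyclohex-2-en-1-yl]acetic acid; 13 2-hydroxy-5-methoxy-1,4-benzoquinone; 14 2-methylbuta-1,3-diene (isoprene)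
Product: 16 2-hydroxy-5-methoxy-3-[(2E)-3-methyl-5-[(1S)-2,6,6-trimethylcyclohex-2-en-1-yl]pent-2-en-1-yl]cyclohexa-2,5-diene-1,4-dione, via NHPI ester 15 (not isolated)
Conditions: N-hydroxyphthalimide (1.05 equiv), N,N'-diisopropylcarbodiimide (1.0 equiv), DMAP (5 mol%), DMA, rt, 2 h; then 14 (10 equiv), 13 (1.5 equiv), Pd(PPh3)4 (5 mol%), Xantphos (6 mol%), 450 nm LEDs, 25 °C, degassed, sealed, no added base
Reagents that add atoms: none
Why: Proposed new method: photoexcited zerovalent palladium reduces 15 by single-electron transfer to give CO2, phthalimide anion and the primary [(1S)-2,6,6-trimethylcyclohex-2-en-1-yl]methyl radical, which adds to the CH2 terminus next to the methyl-bearing carbon of s-trans isoprene (about 1 M, so addition outruns radical rearrangement) to give the (E)-allyl radical; this recombines with monovalent palladium to a divalent allylpalladium cation, the phthalimide counter-anion is protonated by the far more acidic 13, and the resulting quinone enolate attacks the unsubstituted allyl terminus through C3 to give the linear (E)-product, with the stereocentre β to the radical untouched; the closest known reaction types are the visible-light palladium-catalysed three-component 1,4-carbofunctionalisation of 1,3-dienes with alkyl radical precursors and soft nucleophiles, and the palladium-catalysed C-allylation of 2-hydroxy-1,4-quinones.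

## Compound list

1 | 2-methylpropanal (isobutyraldehyde) | CC(C)C=O | starting material
2 | pent-1-en-3-one (ethyl vinyl ketone) | CCC(=O)C=C | starting material
3 | 2,2-dimethyl-5-oxoheptanal (Michael adduct) | CCC(=O)CCC(C)(C)C=O | intermediate
4 | 2,4,4-trimethylcyclohex-2-en-1-one | CC1=CC(C)(C)CCC1=O | intermediate
5 | (1R)-2,4,4-trimethylcyclohex-2-en-1-ol | O[C@H]1C(C)=CC(C)(C)CC1 | intermediate
6 | 1,1,1-trimethoxyethane (trimethyl orthoacetate) | CC(OC)(OC)OC | starting material
7 | 1-methoxyethenyl (1R)-2,4,4-trimethylcyclohex-2-en-1-yl ether (ketene acetal) | C=C(OC)O[C@H]1C(C)=CC(C)(C)CC1 | intermediate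
8 | methyl 2-[(1S)-2,6,6-trimethylcyclohex-2-en-1-yl]acetate | COC(=O)C[C@@H]1C(C)=CCCC1(C)C | intermediate
9 | 2-[(1S)-2,6,6-trimethylcyclohex-2-en-1-yl]acetic acid | OC(=O)C[C@@H]1C(C)=CCCC1(C)C | intermediate
10 | 1,4-benzoquinone | O=C1C=CC(=O)C=C1 | starting material
11 | 2-methoxy-1,4-benzoquinone | COC1=CC(=O)C=CC1=O | intermediate
12 | 2,5-dimethoxy-1,4-benzoquinone | COC1=CC(=O)C(OC)=CC1=O | intermediate
13 | 2-hydroxy-5-methoxy-1,4-benzoquinone | COC1=CC(=O)C(O)=CC1=O | intermediate
14 | 2-methylbuta-1,3-diene (isoprene) | C=CC(C)=C | starting material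
15 | 1,3-dioxoisoindolin-2-yl 2-[(1S)-2,6,6-trimethylcyclohex-2-en-1-yl]acetate (NHPI ester) | O=C(C[C@@H]1C(C)=CCCC1(C)C)ON1C(=O)c2ccccc2C1=O | intermediate
16 | 2-hydroxy-5-methoxy-3-[(2E)-3-methyl-5-[(1S)-2,6,6-trimethylcyclohex-2-en-1-yl]pent-2-en-1-yl]cyclohexa-2,5-diene-1,4-dione | COC1=CC(=O)C(O)=C(C/C=C(\C)CC[C@@H]2C(C)=CCCC2(C)C)C1=O | target

## Step count and risks

Total step count: 6. Longest linear sequence: 4 (steps 1, 2, 3, 6); the quinone branch (steps 4, 5) joins at step 6.

**Most at risk is step 6.** The failure modes are:
- quinone 13 may absorb the blue light or quench the excited palladium;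
- the primary radical may attack 13 directly instead of isoprene;
- some radical attack at the other isoprene terminus and some Z-alkene are expected, to be removed on AgNO3-impregnated silica;
- phthalimide may compete as an N-nucleophile.

The fallback separates the radical step from the quinone. It sets out from 9, which is converted into 15 and this time isolated. Ester 15 is irradiated with isoprene 14 and fac-Ir(ppy)3 (1 mol%) in MeCN/H2O under 450 nm light. Radical addition to isoprene is followed by oxidation of the allyl radical and capture by water. This gives the tertiary allylic alcohol 3-methyl-5-[(1S)-2,6,6-trimethylcyclohex-2-en-1-yl]pent-1-en-3-ol F1 together with its primary isomer (2E)-3-methyl-5-[(1S)-2,6,6-trimethylcyclohex-2-en-1-yl]pent-2-en-1-ol F2. Both ionise to the same allylpalladium species, so the mixture is used directly. In the dark, Pd(PPh3)4 (5 mol%) in dioxane at 60 °C with the acidic quinone 13 gives dehydrative C-allylation, and the route is rejoined at 16.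

**Second is step 3.** The new bond forms next to the gem-dimethyl carbon, and the acid catalyst at 140 °C can dehydrate or ionise the allylic alcohol. The fallback sets out from 5 and uses the neutral Eschenmoser–Claisen variant. N,N-Dimethylacetamide dimethyl acetal in xylene at 140 °C gives N,N-dimethyl-2-[(1S)-2,6,6-trimethylcyclohex-2-en-1-yl]acetamide F3. Iodolactonisation (I2, THF/H2O) cleaves the amide and gives the cis-fused iodolactone 7-iodo-4,4,7a-trimethylhexahydro-1-benzofuran-2(3H)-one F4. Zn in AcOH then opens F4 reductively, regenerates the ring alkene, and returns to the route at 9.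

**Third is step 2.** The enantiomeric excess may fall short of what a single-enantiomer target needs. The fallback sets out from 4 and uses an enzymatic resolution. Luche reduction (NaBH4, CeCl3·7H2O, MeOH) gives racemic 2,4,4-trimethylcyclohex-2-en-1-ol F5. Lipase PS with vinyl acetate acylates the (R)-enantiomer to (1R)-2,4,4-trimethylcyclohex-2-en-1-yl acetate F6. The unreacted (1S)-2,4,4-trimethylcyclohex-2-en-1-ol F7 is separated and recycled to 4 with MnO2. Methanolysis of F6 (K2CO3, MeOH) returns to the route at 5.

## Further compounds

F1 | step 6 | 3-methyl-5-[(1S)-2,6,6-trimethylcyclohex-2-en-1-yl]pent-1-en-3-ol (both C3 epimers) | C=CC(C)(O)CC[C@@H]1C(C)=CCCC1(C)C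
F2 | step 6 | (2E)-3-methyl-5-[(1S)-2,6,6-trimethylcyclohex-2-en-1-yl]pent-2-en-1-ol | OC/C=C(\C)CC[C@@H]1C(C)=CCCC1(C)C
F3 | step 3 | N,N-dimethyl-2-[(1S)-2,6,6-trimethylcyclohex-2-en-1-yl]acetamide | CN(C)C(=O)C[C@@H]1C(C)=CCCC1(C)C
F4 | step 3 | 7-iodo-4,4,7a-trimethylhexahydro-1-benzofuran-2(3H)-one (cis-fused lactone, iodine trans to the lactone oxygen) | O=C1O[C@]2(C)[C@@H](I)CCC(C)(C)[C@@H]2C1
F5 | step 2 | racemic 2,4,4-trimethylcyclohex-2-en-1-ol | CC1=CC(C)(C)CCC1O
F6 | step 2 | (1R)-2,4,4-trimethylcyclohex-2-en-1-yl acetate | CC(=O)O[C@H]1C(C)=CC(C)(C)CC1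
F7 | step 2 | (1S)-2,4,4-trimethylcyclohex-2-en-1-ol | O[C@@H]1C(C)=CC(C)(C)CC1
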